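## Retrosynthetic overview

1. Feature: ring A (C4a, C5, C6, C7, C8, C8a) bears oxygen on every second carbon (O5, O7, O1) and PhCO on C8. This is the pattern of a folded benzoyl-started tetraketide, and only O1 on C8a is acylated (by C2 of ring B).
2. C6–prenyl is cut last, as the [3,3] shift of an O5 1,1-dimethylallyl ether onto C6, the one unsubstituted ring carbon, after O5–CH3 cleavage.
3. C8–C8a and O1–C2 are cut together. This unfolds rings A and B to a 3-substituted 4-methoxy-6-phenacyl-2-pyrone (C2′ = C8a, C3′ = C4a, C4′ = C5, C5′ = C6, C6′ = C7, phenacyl CH2 = C8).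
4. C4–C4a comes from an iminium-catalysed Michael addition of pyrone C3′ to cinnamaldehyde, which sets 4R. The phenacyl arm is built on the pyrone 6-methyl group before that, while no enolisable ester is present.
5. Ring order: purchased pyrone, then a temporary lactol/enol-lactone ring (made in step 2, opened in step 4), then ring A and ring B in one operation.

Key step: step 5

Numbering: O1 to C8a are the chroman-2-one atoms of the target and label the same atoms in all precursors. Primed numbers are pyrone positions.

Configuration: the target SMILES reads as 4R (C4a > phenyl > C3 > H).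

Assumption: the facial sense of step 2 follows the accepted steric-shielding model for diarylprolinol silyl ether iminium ions, so the (R)-catalyst gives 4R. If the sense proved opposite, the (S)-catalyst would be used with no other change.

Design rule: from step 5 onwards no step uses a nucleophilic or hydrolytic base, because an opened lactone could re-close on O5 once that oxygen is free.

## Route

Step 1
Reactants: 1 4-hydroxy-6-methyl-2H-pyran-2-one; 2 methyl benzoate
Product: 3 4-hydroxy-6-(2-oxo-2-phenylethyl)-2H-pyran-2-one
Conditions: LDA (3.3 equiv), THF, −78 to −30 °C; 2, −78 °C to rt; 2 M HCl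
Reagents that add atoms: none
Why: Crossed Claisen condensation of the O,C-dianion of 1, which reacts through its more basic exocyclic CH2 terminus with the non-enolisable ester 2 while the third equivalent of base absorbs the acidic CH2 of 3; the acylation is placed first because later intermediates carry an enolisable side-chain ester that would compete for the excess base.

Step 2
Reactants: 3 4-hydroxy-6-(2-oxo-2-phenylethyl)-2H-pyran-2-one; 4 (E)-cinnamaldehyde
Product: 6 (4R)-2-hydroxy-7-(2-oxo-2-phenylethyl)-4-phenyl-3,4-dihydro-2H,5H-pyrano[4,3-b]pyran-5-one as an anomer mixture, via open-chain aldehyde 5 (not isolated)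
Conditions: (R)-α,α-diphenylprolinol trimethylsilyl ether (10 mol %), PhCO2H (10 mol %), CH2Cl2, 10 °C
Reagents that add atoms: none
Why: Iminium-catalysed asymmetric Michael addition: the CPh2(OTMS) group of the (R)-catalyst covers one face of the s-trans E-iminium ion of 4, so the fully enolised C3′ of 3, a far better nucleophile than the phenacyl CH2, should add to the open Re face of C-β and set C4 as R, after which O4′ traps aldehyde 5 as the lactol and so suppresses the reverse reaction.

Step 3
Reactants: 6 (4R)-2-hydroxy-7-(2-oxo-2-phenylethyl)-4-phenyl-3,4-dihydro-2H,5H-pyrano[4,3-b]pyran-5-one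
Product: 7 (4R)-7-(2-oxo-2-phenylethyl)-4-phenyl-3,4-dihydro-2H,5H-pyrano[4,3-b]pyran-2,5-dione
Conditions: DMP (1.2 equiv), CH2Cl2, 0 °C to rt
Reagents that add atoms: none
Why: Lactol-to-lactone oxidation with a hypervalent iodine(V) reagent under neutral conditions, fast at the hemiacetal C–H and without effect on C4, the pyrone or the phenacyl CH2.

Step 4
Reactants: 7 (4R)-7-(2-oxo-2-phenylethyl)-4-phenyl-3,4-dihydro-2H,5H-pyrano[4,3-b]pyran-2,5-dione
Product: 9 methyl (R)-3-[4-methoxy-2-oxo-6-(2-oxo-2-phenylethyl)-2H-pyran-3-yl]-3-phenylpropanoate, via hydroxy ester 8 (not isolated)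
Conditions: KHCO3 (1.1 equiv), MeOH, rt; evaporate; Me2SO4 (1.05 equiv), acetone, 45 °C
Reagents that add atoms: methanol CO; dimethyl sulfate COS(=O)(=O)OC
Why: Methanolysis of an activated enol ester followed by O-alkylation of a vinylogous carboxylate: the pyronate (pKa of its acid about 5) is a good leaving group, hydrogencarbonate holds O4′ as the preformed potassium salt but is too weak to enolise the phenacyl CH2 or the ester, and the hard electrophile should methylate that salt on O4′ (future O5) to give the 4-methoxy-2-pyrone, with C4 untouched since no ester enolate is formed.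

Step 5
Reactants: 9 methyl (R)-3-[4-methoxy-2-oxo-6-(2-oxo-2-phenylethyl)-2H-pyran-3-yl]-3-phenylpropanoate
Product: 12 (4R)-8-benzoyl-7-hydroxy-5-methoxy-4-phenylchroman-2-one, via open-chain enol ether 10 (not isolated), via benzophenone ester 11 (not isolated)
Conditions: Mg(OMe)2 (3 equiv), MeOH, reflux; 2 M HCl, 0 °C; crude extract, p-TsOH (5 mol %), PhMe, 80 °C
Reagents that add atoms: none
Why: Mg2+-assisted methoxide adds to the pyrone carbonyl C2′ and opens the ring to enol ether 10, in which the new methyl ester (future C8a) and the 1,3-diketone arm stand cis on the C4a=C5 double bond; the diketone enolate then attacks that ester through C8, methoxide leaves, and enolisation to benzophenone 11 makes the sequence irreversible. The closest known reactions are the base-induced rearrangement of 4-alkoxy-6-(2-oxoalkyl)-2-pyrones to acylphloroglucinol ethers, which is the Claisen cyclisation of a 3,5,7-triketo ester, and the acid-catalysed lactonisation of 3-(2-hydroxyaryl)propanoates. Ring A closes 6-exo-trig (C8 onto the C8a ester carbonyl) and ring B closes 6-exo-trig (O1 onto the C2 ester carbonyl), the latter only after acidification and removal of methanol, because basic methanol keeps the aryl lactone open. No stereocenter is formed, and C4 should be retained because its hydrogen is activated by no carbonyl group and the enol-ether carbon C4a cannot depart as a stabilised carbanion. Carbon–carbon closure must follow the Claisen and not the aldol mode, which is secured by C4a being fully substituted and locked as an enol ether, and the lactone must form on O1, which is secured by the methyl group on O5 and by O7 lying meta to the side chain. Methoxide matches the O5 methyl ether and both esters, so that any exchange at C5, C8a or C2 is degenerate.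

Step 6
Reactants: 12 (4R)-8-benzoyl-7-hydroxy-5-methoxy-4-phenylchroman-2-one
Product: 13 (4R)-8-benzoyl-5,7-dihydroxy-4-phenylchroman-2-one
Conditions: BBr3 (4 equiv), CH2Cl2, −78 to 0 °C; ice-water
Reagents that add atoms: none
Why: Lewis-acid cleavage of an aryl methyl ether with BBr3, run before the acid-sensitive prenyl group is present; the lactone should stay on O1 because the medium holds no nucleophile that opens it and a direct O1-to-O5 acyl shift would need a tetrahedral intermediate bridged across the planar ring carbon C4a, which is geometrically out of reach.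

Step 7
Reactants: 14 2-methylbut-3-en-2-ol; 15 di-tert-butyl dicarbonate
Product: 16 tert-butyl 2-methylbut-3-en-2-yl carbonate
Conditions: n-BuLi (1.05 equiv), THF, −78 to 0 °C; 15, 0 °C to rt; H2O
Reagents that add atoms: none
Why: Acylation of the lithium alkoxide of a tertiary allylic alcohol with Boc2O gives the mixed carbonate that serves as the π-allyl precursor.

Step 8
Reactants: 13 (4R)-8-benzoyl-5,7-dihydroxy-4-phenylchroman-2-one; 16 tert-butyl 2-methylbut-3-en-2-yl carbonate
Product: 17 (4R)-8-benzoyl-7-hydroxy-5-[(2-methylbut-3-en-2-yl)oxy]-4-phenylchroman-2-one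
Conditions: 16 (1.2 equiv), Pd(PPh3)4 (5 mol %), THF, 0 °C
Reagents that add atoms: none
Why: Palladium-catalysed decarboxylative O-allylation (Tsuji–Trost type): ionisation of 16 gives the 1,1-dimethyl-π-allyl complex, CO2 and tert-butoxide, the latter deprotonates the free O5–H rather than the O7–H that is hydrogen-bonded to the benzoyl group, and at low temperature the phenoxide should attack the more substituted allyl terminus under neutral conditions that leave the lactone closed, any O7 ether being harmless because its [3,3] shift also ends at C6.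

Step 9
Reactants: 17 (4R)-8-benzoyl-7-hydroxy-5-[(2-methylbut-3-en-2-yl)oxy]-4-phenylchroman-2-one
Product: 19 (4R)-8-benzoyl-5,7-dihydroxy-6-(3-methylbut-2-en-1-yl)-4-phenylchroman-2-one, via cyclohexadienone 18 (not isolated)
Conditions: PhMe, 110 °C
Reagents that add atoms: none
Why: Aromatic Claisen rearrangement: the [3,3] shift from O5 can reach only C6 because the other ortho carbon C4a is substituted, it inverts the allyl unit so that the tertiary ether delivers the linear prenyl group, and dienone 18 re-aromatises by enolisation without involving C4 or the lactone.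

## Compound list

1 | 4-hydroxy-6-methyl-2H-pyran-2-one | Cc1cc(O)cc(=O)o1 | starting material
2 | methyl benzoate | COC(=O)c1ccccc1 | starting material
3 | 4-hydroxy-6-(2-oxo-2-phenylethyl)-2H-pyran-2-one | O=C(Cc1cc(O)cc(=O)o1)c1ccccc1 | intermediate
4 | (E)-cinnamaldehyde | O=C/C=C/c1ccccc1 | starting material
5 | (R)-3-[4-hydroxy-2-oxo-6-(2-oxo-2-phenylethyl)-2H-pyran-3-yl]-3-phenylpropanal | Oc1cc(CC(=O)c2ccccc2)oc(=O)c1[C@@H](c1ccccc1)CC=O | intermediate
6 | (4R)-2-hydroxy-7-(2-oxo-2-phenylethyl)-4-phenyl-3,4-dihydro-2H,5H-pyrano[4,3-b]pyran-5-one (C2 anomers) | OC1C[C@H](c2ccccc2)c2c(O1)cc(CC(=O)c1ccccc1)oc2=O | intermediate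
7 | (4R)-7-(2-oxo-2-phenylethyl)-4-phenyl-3,4-dihydro-2H,5H-pyrano[4,3-b]pyran-2,5-dione | O=C1C[C@H](c2ccccc2)c2c(O1)cc(CC(=O)c1ccccc1)oc2=O | intermediate
8 | methyl (R)-3-[4-hydroxy-2-oxo-6-(2-oxo-2-phenylethyl)-2H-pyran-3-yl]-3-phenylpropanoate | Oc1cc(CC(=O)c2ccccc2)oc(=O)c1[C@@H](c1ccccc1)CC(=O)OC | intermediate
9 | methyl (R)-3-[4-methoxy-2-oxo-6-(2-oxo-2-phenylethyl)-2H-pyran-3-yl]-3-phenylpropanoate | COc1cc(CC(=O)c2ccccc2)oc(=O)c1[C@@H](c1ccccc1)CC(=O)OC | intermediate
10 | dimethyl (2E,3R)-2-(1-methoxy-3,5-dioxo-5-phenylpentylidene)-3-phenylpentanedioate | COC(=O)/C([C@@H](c1ccccc1)CC(=O)OC)=C(/OC)CC(=O)CC(=O)c1ccccc1 | intermediate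
11 | methyl (R)-3-(3-benzoyl-2,4-dihydroxy-6-methoxyphenyl)-3-phenylpropanoate | COc1cc(O)c(C(=O)c2ccccc2)c(O)c1[C@@H](c1ccccc1)CC(=O)OC | intermediate
12 | (4R)-8-benzoyl-7-hydroxy-5-methoxy-4-phenylchroman-2-one | COc1cc(O)c(C(=O)c2ccccc2)c2c1[C@@H](c1ccccc1)CC(=O)O2 | intermediate
13 | (4R)-8-benzoyl-5,7-dihydroxy-4-phenylchroman-2-one | Oc1cc(O)c(C(=O)c2ccccc2)c2c1[C@@H](c1ccccc1)CC(=O)O2 | intermediate
14 | 2-methylbut-3-en-2-ol | C=CC(C)(C)O | starting material
15 | di-tert-butyl dicarbonate | CC(C)(C)OC(=O)OC(=O)OC(C)(C)C | starting material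
16 | tert-butyl 2-methylbut-3-en-2-yl carbonate | C=CC(C)(C)OC(=O)OC(C)(C)C | intermediate
17 | (4R)-8-benzoyl-7-hydroxy-5-[(2-methylbut-3-en-2-yl)oxy]-4-phenylchroman-2-one | C=CC(C)(C)Oc1cc(O)c(C(=O)c2ccccc2)c2c1[C@@H](c1ccccc1)CC(=O)O2 | intermediate
18 | (4R)-8-benzoyl-7-hydroxy-6-(3-methylbut-2-en-1-yl)-4-phenyl-3,4-dihydro-2H-chromene-2,5(6H)-dione (C6 epimers) | CC(C)=CCC1C(O)=C(C(=O)c2ccccc2)C2=C(C1=O)[C@@H](c1ccccc1)CC(=O)O2 | intermediate
19 | (4R)-8-benzoyl-5,7-dihydroxy-6-(3-methylbut-2-en-1-yl)-4-phenylchroman-2-one (CNP0337570.1) | CC(C)=CCc1c(O)c(C(=O)c2ccccc2)c2c(c1O)[C@@H](c1ccccc1)CC(=O)O2 | target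

## Step count and risks

Total steps: 9. Longest linear sequence: 8 (steps 1, 2, 3, 4, 5, 6, 8, 9).

**Step 5.**
- Base first removes a phenacyl proton. The extended enolate may leave the pyrone carbonyl too electron-rich, and too crowded by the C4 substituent, for methoxide to open it.
- The push–pull ester of the opened chain may resist attack by carbon, or the chain may close through oxygen instead.
- Long heating in base may erode C4.
- The fallback sets out from 3 and 4 and comes back at 12, and it moves aromatisation ahead of the stereocenter.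
- Compound 3 is turned into its potassium salt and methylated as in step 4 to 4-methoxy-6-(2-oxo-2-phenylethyl)-2H-pyran-2-one F1.
- The pyrone of F1, unsubstituted at C3′, is rearranged with Mg(OMe)2 in methanol to 2,6-dihydroxy-4-methoxybenzophenone F2.
- The two free ring carbons of F2 are equivalent. An iminium-catalysed Friedel–Crafts-type Michael addition to 4 with the catalyst of step 2, followed by hemiacetal closure through the neighbouring hydroxyl, can therefore give only [(4R)-2,7-dihydroxy-5-methoxy-4-phenyl-3,4-dihydro-2H-chromen-8-yl](phenyl)methanone F3.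
- Oxidation of F3 with Ag2CO3 on Celite in toluene gives 12.

**Step 8.**
- The O5 aryloxide is stabilised by the para benzoyl group and is therefore a good leaving group. Palladium may re-ionise the tertiary ether and let the allyl unit drift to the linear O-isomer.
- A second etherification at O7 may also set in.
- The fallback sets out from 13 and comes back at 17, and it forms the tertiary C–O bond without a π-allyl intermediate.
- Copper-catalysed propargylic etherification (3-chloro-3-methylbut-1-yne, catalytic CuCl2, DBU, MeCN, 0 °C) gives (4R)-8-benzoyl-7-hydroxy-5-[(2-methylbut-3-yn-2-yl)oxy]-4-phenylchroman-2-one F4.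
- Semi-hydrogenation of F4 (H2, Pd/CaCO3–Pb, quinoline, EtOAc) gives 17.

**Step 4.**
- Methylation may spill over to the phenacyl enolate once O4′ is capped.
- It may also take place on the lactone carbonyl oxygen, where salt formation is incomplete, and lead into the 4-pyranone series.
- The fallback sets out from 1 and 4 and comes back at 9, and it methylates before the phenacyl group exists.
- Compound 1 adds to 4 under the conditions of step 2 to give (4R)-2-hydroxy-7-methyl-4-phenyl-3,4-dihydro-2H,5H-pyrano[4,3-b]pyran-5-one F5.
- DMP oxidation of F5 gives (4R)-7-methyl-4-phenyl-3,4-dihydro-2H,5H-pyrano[4,3-b]pyran-2,5-dione F6.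
- Methanolysis of F6 gives methyl (R)-3-(4-hydroxy-6-methyl-2-oxo-2H-pyran-3-yl)-3-phenylpropanoate F7.
- Treatment of F7 with Me2SO4 and K2CO3 in acetone gives methyl (R)-3-(4-methoxy-6-methyl-2-oxo-2H-pyran-3-yl)-3-phenylpropanoate F8.
- One equivalent of LiHMDS (THF, −78 °C) then removes the most acidic proton of F8, that of the 6-methyl group.
- N-methoxy-N-methylbenzamide holds the adduct as its chelated tetrahedral form until the quench. No second equivalent of base, which would enolise the side-chain ester, is therefore needed, and 9 results.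

Further compounds
F1 | step 5 | 4-methoxy-6-(2-oxo-2-phenylethyl)-2H-pyran-2-one | COc1cc(CC(=O)c2ccccc2)oc(=O)c1
F2 | step 5 | 2,6-dihydroxy-4-methoxybenzophenone | COc1cc(O)c(C(=O)c2ccccc2)c(O)c1
F3 | step 5 | [(4R)-2,7-dihydroxy-5-methoxy-4-phenyl-3,4-dihydro-2H-chromen-8-yl](phenyl)methanone | COc1cc(O)c(C(=O)c2ccccc2)c2c1[C@@H](c1ccccc1)CC(O)O2
F4 | step 8 | (4R)-8-benzoyl-7-hydroxy-5-[(2-methylbut-3-yn-2-yl)oxy]-4-phenylchroman-2-one | C#CC(C)(C)Oc1cc(O)c(C(=O)c2ccccc2)c2c1[C@@H](c1ccccc1)CC(=O)O2
F5 | step 4 | (4R)-2-hydroxy-7-methyl-4-phenyl-3,4-dihydro-2H,5H-pyrano[4,3-b]pyran-5-one | OC1C[C@H](c2ccccc2)c2c(O1)cc(C)oc2=O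
F6 | step 4 | (4R)-7-methyl-4-phenyl-3,4-dihydro-2H,5H-pyrano[4,3-b]pyran-2,5-dione | O=C1C[C@H](c2ccccc2)c2c(O1)cc(C)oc2=O
F7 | step 4 | methyl (R)-3-(4-hydroxy-6-methyl-2-oxo-2H-pyran-3-yl)-3-phenylpropanoate | Cc1cc(O)c([C@@H](c2ccccc2)CC(=O)OC)c(=O)o1
F8 | step 4 | methyl (R)-3-(4-methoxy-6-methyl-2-oxo-2H-pyran-3-yl)-3-phenylpropanoate | Cc1cc(OC)c([C@@H](c2ccccc2)CC(=O)OC)c(=O)o1
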